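**Retrosynthetic overview**
- Target: 4-[(2,4-dihydroxy-6-pentylbenzoyl)oxy]-2-hydroxy-6-propylbenzoic acid, a depside. Ring B (the propyl salicylate half) is bought as an arene; ring A (the pentyl resorcylate half) is built last, directly on the ester oxygen of ring B.
- Feature used: in ring A (C1 bears the ester carbonyl, C2 and C4 the hydroxyls, C6 the pentyl), C1 and C6 are the two sp carbons of an oct-2-ynoate, and C2 to C5 with both oxygens are a 1,3-bis(silyloxy)diene. Disconnect C1–C2 and C5–C6 (Diels–Alder, then retro-Diels–Alder loss of 2-methylpropene).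
- Dienophile: the ring B aryl oct-2-ynoate, from O4-selective esterification of benzyl 2,4-dihydroxy-6-propylbenzoate (5-propylresorcinol: formylation, chlorite oxidation, benzylation). Diene: dimedone, two silylations.
- Ring order: ring B is present from the start, ring A is formed in the key step; desilylation and hydrogenolysis of the benzyl ester finish the synthesis.

Key step: step 7

Remark on the chemistry: direct carboxylation of a 5-alkylresorcinol is not reliably regioselective, so the ring B carboxyl is introduced by formylation and oxidation. The chelated ring B phenol is silylated in the flask just before the cycloaddition so that no acidic proton meets the silyl dienol ether; all three silyl groups are removed together in step 8.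

**Step 1**
Reactants: 1 5-propylresorcinol (5-propylbenzene-1,3-diol)
Product: 3 2,4-dihydroxy-6-propylbenzaldehyde, via aryl iminium chloride 2 (not isolated)
Conditions: POCl3 (1.2 equiv), DMF, 0 °C to rt; then H2O, rt
Reagents that add atoms: N,N-dimethylformamide, CN(C)C=O; water, O
Why: Vilsmeier–Haack formylation, in which the chloroiminium ion attacks the ring position para to one hydroxyl and ortho to the other (the established site for orcinol and olivetol) and water then hydrolyses iminium 2 to the aldehyde.

**Step 2**
Reactants: 3 2,4-dihydroxy-6-propylbenzaldehyde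
Product: 4 2,4-dihydroxy-6-propylbenzoic acid
Conditions: NaClO2, NaH2PO4, DMSO/H2O, 0 °C to rt
Reagents that add atoms: sodium chlorite, [Na+].[O-]Cl=O
Why: Pinnick (Lindgren) chlorite oxidation of the aldehyde under buffered conditions, with DMSO consuming the hypochlorous acid by-product so that the electron-rich ring should not be chlorinated, and with no peroxide present that could trigger a Dakin cleavage.

**Step 3**
Reactants: 4 2,4-dihydroxy-6-propylbenzoic acid
Product: 5 benzyl 2,4-dihydroxy-6-propylbenzoate
Conditions: BnBr (1.05 equiv), KHCO3, DMF, rt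
Reagents that add atoms: benzyl bromide, BrCc1ccccc1
Why: SN2 alkylation of the carboxylate, since bicarbonate deprotonates only the carboxylic acid and leaves the phenols un-ionised, and room temperature avoids decarboxylation of the resorcylic acid.

**Step 4**
Reactants: 5 benzyl 2,4-dihydroxy-6-propylbenzoate; 6 oct-2-ynoic acid
Product: 7 benzyl 2-hydroxy-4-(oct-2-ynoyloxy)-6-propylbenzoate
Conditions: DCC (1.1 equiv), DMAP (5 mol%), CH2Cl2, 0 °C
Reagents that add atoms: none
Why: Steglich esterification, selective for the free O4 hydroxyl because the O2 hydroxyl is hydrogen-bonded to and flanked by the benzyl ester, while the linear ynoic acid is unhindered and low temperature with little DMAP limits conjugate addition to the triple bond.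

**Step 5**
Reactants: 8 dimedone (5,5-dimethylcyclohexane-1,3-dione)
Product: 9 5,5-dimethyl-3-(trimethylsilyloxy)cyclohex-2-en-1-one
Conditions: Me3SiCl, Et3N, THF, 0 °C to rt; filter, distil
Reagents that add atoms: chlorotrimethylsilane, C[Si](C)(C)Cl
Why: O-silylation of the enol form of the cyclic 1,3-diketone, giving the vinylogous silyl ester.

**Step 6**
Reactants: 9 5,5-dimethyl-3-(trimethylsilyloxy)cyclohex-2-en-1-one
Product: 11 5,5-dimethyl-1,3-bis(trimethylsilyloxy)cyclohexa-1,3-diene, via lithium dienolate 10 (not isolated)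
Conditions: LiN(iPr)2, THF, −78 °C; then Me3SiCl, −78 °C to rt; pentane, filter, distil
Reagents that add atoms: chlorotrimethylsilane, C[Si](C)(C)Cl
Why: kinetic deprotonation of the vinylogous ester followed by O-silylation of the lithium dienolate, where the symmetry of dimedone means that either deprotonation site leads to the same 1,3-bis(silyloxy)-1,3-diene.

**Step 7**
Reactants: 7 benzyl 2-hydroxy-4-(oct-2-ynoyloxy)-6-propylbenzoate; 11 5,5-dimethyl-1,3-bis(trimethylsilyloxy)cyclohexa-1,3-diene
Product: 14 benzyl 4-{[6-pentyl-2,4-bis(trimethylsilyloxy)benzoyl]oxy}-6-propyl-2-(trimethylsilyloxy)benzoate, via ring B silyl ether 12 (not isolated), via bicyclo[2.2.2]octadiene adduct 13 (not isolated)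
Conditions: BSA (1.5 equiv), MeCN, 50 °C, evaporate; then 11 (4 equiv), neat, sealed tube, 140 °C; excess 11 removed by bulb-to-bulb distillation
Reagents that add atoms: N,O-bis(trimethylsilyl)acetamide (BSA), CC(=N[Si](C)(C)C)O[Si](C)(C)C
Why: After BSA has silylated the chelated phenol, the s-cis-locked, electron-rich diene 11 adds suprafacially to the electron-poor triple bond of aryl ynoate 12 in a concerted but asynchronous thermal [4+2] cycloaddition, the bond from the diene CH terminus to the ynoate β-carbon forming ahead of the bond from the oxygenated terminus to the α-carbon. The closest known reaction type is the Diels–Alder/retro-Diels–Alder (Alder–Rickert) benzannulation of alkynoates with dimedone-derived 1,3-bis(silyloxy)cyclohexadienes, which gives resorcylates. Ring A is closed by this intermolecular (4+2) cycloaddition, which forms C1–C2 and C5–C6 in one event to give bicyclo[2.2.2]octadiene 13, and a thermal cycloreversion then expels the CH2–CMe2 bridge as 2-methylpropene, driven by aromatisation and loss of a gas. No stereocentre needs control, because the two bridgehead centres of racemic 13 disappear on aromatisation. The selectivity needed is regiochemical: both silyloxy groups raise the HOMO coefficient at the unsubstituted diene terminus, which therefore bonds to the pentyl-bearing β-carbon (largest LUMO coefficient) and places the oxygenated terminus next to the ester carbon, giving the 2,4-dioxygenated 6-pentyl pattern. The aryl ester makes the ynoate a better dienophile than an alkyl ynoate, and the benzyl ester, the aryl silyl ether and the ester link between the rings should be inert under neutral thermal conditions.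

**Step 8**
Reactants: 14 benzyl 4-{[6-pentyl-2,4-bis(trimethylsilyloxy)benzoyl]oxy}-6-propyl-2-(trimethylsilyloxy)benzoate
Product: 15 benzyl 4-[(2,4-dihydroxy-6-pentylbenzoyl)oxy]-2-hydroxy-6-propylbenzoate
Conditions: 1 M HCl, THF, 0 °C to rt
Reagents that add atoms: none
Why: acid-catalysed hydrolysis of aryl trimethylsilyl ethers, which should be far faster than hydrolysis of the hindered aryl ester or the benzyl ester.

**Step 9**
Reactants: 15 benzyl 4-[(2,4-dihydroxy-6-pentylbenzoyl)oxy]-2-hydroxy-6-propylbenzoate
Product: 16 4-[(2,4-dihydroxy-6-pentylbenzoyl)oxy]-2-hydroxy-6-propylbenzoic acid (target)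
Conditions: H2 (1 atm), 10% Pd/C, EtOAc, rt
Reagents that add atoms: none
Why: catalytic hydrogenolysis of the benzyl ester C–O bond under neutral conditions at room temperature, which should leave the aryl ester and the arenes untouched and avoid decarboxylation.

**Compound list**
1 | 5-propylresorcinol (5-propylbenzene-1,3-diol) | CCCc1cc(O)cc(O)c1 | starting material
2 | N-[(2,4-dihydroxy-6-propylphenyl)methylidene]-N-methylmethanaminium chloride | CCCc1cc(O)cc(O)c1C=[N+](C)C.[Cl-] | intermediate (not isolated)
3 | 2,4-dihydroxy-6-propylbenzaldehyde | CCCc1cc(O)cc(O)c1C=O | intermediate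
4 | 2,4-dihydroxy-6-propylbenzoic acid | CCCc1cc(O)cc(O)c1C(=O)O | intermediate
5 | benzyl 2,4-dihydroxy-6-propylbenzoate | CCCc1cc(O)cc(O)c1C(=O)OCc1ccccc1 | intermediate
6 | oct-2-ynoic acid | CCCCCC#CC(=O)O | starting material
7 | benzyl 2-hydroxy-4-(oct-2-ynoyloxy)-6-propylbenzoate | CCCCCC#CC(=O)Oc1cc(O)c(C(=O)OCc2ccccc2)c(CCC)c1 | intermediate
8 | dimedone (5,5-dimethylcyclohexane-1,3-dione) | CC1(C)CC(=O)CC(=O)C1 | starting material
9 | 5,5-dimethyl-3-(trimethylsilyloxy)cyclohex-2-en-1-one | CC1(C)CC(=O)C=C(O[Si](C)(C)C)C1 | intermediate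
10 | lithium 3,3-dimethyl-5-(trimethylsilyloxy)cyclohexa-1,5-dien-1-olate | [Li+].[O-]C1=CC(C)(C)CC(O[Si](C)(C)C)=C1 | intermediate (not isolated)
11 | 5,5-dimethyl-1,3-bis(trimethylsilyloxy)cyclohexa-1,3-diene | CC1(C)CC(O[Si](C)(C)C)=CC(O[Si](C)(C)C)=C1 | intermediate
12 | benzyl 4-(oct-2-ynoyloxy)-6-propyl-2-(trimethylsilyloxy)benzoate | CCCCCC#CC(=O)Oc1cc(O[Si](C)(C)C)c(C(=O)OCc2ccccc2)c(CCC)c1 | intermediate (not isolated)
13 | racemic benzyl 4-{[8,8-dimethyl-3-pentyl-1,5-bis(trimethylsilyloxy)bicyclo[2.2.2]octa-2,5-dien-2-yl]carbonyloxy}-6-propyl-2-(trimethylsilyloxy)benzoate | CCCCCC1=C(C(=O)Oc3cc(O[Si](C)(C)C)c(C(=O)OCc4ccccc4)c(CCC)c3)C2(O[Si](C)(C)C)C=C(O[Si](C)(C)C)C1C(C)(C)C2 | intermediate (not isolated)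
14 | benzyl 4-{[6-pentyl-2,4-bis(trimethylsilyloxy)benzoyl]oxy}-6-propyl-2-(trimethylsilyloxy)benzoate | CCCCCc1cc(O[Si](C)(C)C)cc(O[Si](C)(C)C)c1C(=O)Oc1cc(O[Si](C)(C)C)c(C(=O)OCc2ccccc2)c(CCC)c1 | intermediate
15 | benzyl 4-[(2,4-dihydroxy-6-pentylbenzoyl)oxy]-2-hydroxy-6-propylbenzoate | CCCCCc1cc(O)cc(O)c1C(=O)Oc1cc(O)c(C(=O)OCc2ccccc2)c(CCC)c1 | intermediate
16 | 4-[(2,4-dihydroxy-6-pentylbenzoyl)oxy]-2-hydroxy-6-propylbenzoic acid | CCCCCc1cc(O)cc(O)c1C(=O)Oc1cc(O)c(C(=O)O)c(CCC)c1 | target

**Step count**
Total: 9 steps. Longest linear sequence: 7 steps (steps 1, 2, 3, 4, 7, 8, 9 from 5-propylresorcinol); steps 5 and 6 form the diene branch.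

**Steps most likely to fail**

Step 7. The cycloaddition of the β-alkyl ynoate may be slow relative to thermal decay of the silyl dienol ether, the regiochemistry may be poor, or the extrusion may be incomplete. The fallback sets out from 5 and comes back at 16, bringing ring A in preformed by the classical depside esterification. Purchased olivetol F1 is formylated (POCl3, DMF, then water) to 2,4-dihydroxy-6-pentylbenzaldehyde F2, benzylated (BnBr, K2CO3, DMF) to 2,4-bis(benzyloxy)-6-pentylbenzaldehyde F3, and oxidised (NaClO2, NaH2PO4, 2-methylbut-2-ene, t-BuOH/H2O) to 2,4-bis(benzyloxy)-6-pentylbenzoic acid F4. F4 and phenol 5 are joined with trifluoroacetic anhydride in toluene at room temperature to benzyl 4-{[2,4-bis(benzyloxy)-6-pentylbenzoyl]oxy}-2-hydroxy-6-propylbenzoate F5. Hydrogenolysis of all three benzyl groups (H2, Pd/C, EtOAc) then gives 16 directly.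

Step 2. Hypochlorous acid or chlorine dioxide may chlorinate or oxidatively degrade the unprotected electron-rich ring, and the product acid may decarboxylate during work-up. The fallback sets out from 3 and comes back at 5, doing the oxidation on a protected ring. Aldehyde 3 is converted with NaH and chloromethyl methyl ether in DMF to 2,4-bis(methoxymethoxy)-6-propylbenzaldehyde F6. Chlorite oxidation with 2-methylbut-2-ene as scavenger gives 2,4-bis(methoxymethoxy)-6-propylbenzoic acid F7, and BnBr with K2CO3 in DMF gives benzyl 2,4-bis(methoxymethoxy)-6-propylbenzoate F8. HCl in methanol removes both acetals to give 5.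

Step 4. DMAP or a phenol may add in conjugate fashion to the activated ynoate, base may isomerise it to the allenoate, the O-acylisourea may rearrange to an N-acylurea, or O2 may be over-acylated. The fallback sets out from 6 (with 5) and comes back at 7, avoiding the carbodiimide and the nucleophilic catalyst. Acid 6 is converted with oxalyl chloride and catalytic DMF in CH2Cl2 at 0 °C to oct-2-ynoyl chloride F9, which is added to 5 and 2,6-lutidine in CH2Cl2 at −40 °C to give 7.

**Further compounds**
F1 | step 7 | olivetol (5-pentylbenzene-1,3-diol) | CCCCCc1cc(O)cc(O)c1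
F2 | step 7 | 2,4-dihydroxy-6-pentylbenzaldehyde | CCCCCc1cc(O)cc(O)c1C=O
F3 | step 7 | 2,4-bis(benzyloxy)-6-pentylbenzaldehyde | CCCCCc1cc(OCc2ccccc2)cc(OCc2ccccc2)c1C=O
F4 | step 7 | 2,4-bis(benzyloxy)-6-pentylbenzoic acid | CCCCCc1cc(OCc2ccccc2)cc(OCc2ccccc2)c1C(=O)O
F5 | step 7 | benzyl 4-{[2,4-bis(benzyloxy)-6-pentylbenzoyl]oxy}-2-hydroxy-6-propylbenzoate | CCCCCc1cc(OCc2ccccc2)cc(OCc2ccccc2)c1C(=O)Oc1cc(O)c(C(=O)OCc2ccccc2)c(CCC)c1
F6 | step 2 | 2,4-bis(methoxymethoxy)-6-propylbenzaldehyde | CCCc1cc(OCOC)cc(OCOC)c1C=O
F7 | step 2 | 2,4-bis(methoxymethoxy)-6-propylbenzoic acid | CCCc1cc(OCOC)cc(OCOC)c1C(=O)O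
F8 | step 2 | benzyl 2,4-bis(methoxymethoxy)-6-propylbenzoate | CCCc1cc(OCOC)cc(OCOC)c1C(=O)OCc1ccccc1
F9 | step 4 | oct-2-ynoyl chloride | CCCCCC#CC(=O)Cl
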